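**Conventions.** The ring carbons are numbered as in the target. C1 and C4 carry the imidazoles, C2 and C3 carry the CH2N arms, and C1 is bonded to C2. Systematic names in the compound list use their own locants.

## The problem

Sceptrin (21) is a cyclobutane with one hydrogen and one substituent on every ring carbon. C1 and C4 each carry a 2-aminoimidazol-4-yl ring, and C2 and C3 each carry a CH2NH–CO–(4-bromopyrrol-2-yl) arm. All neighbours are trans, and a twofold axis runs through the midpoints of the C1–C4 and C2–C3 bonds. The four contiguous stereocentres (1S,2R,3R,4S) are therefore two symmetry-related pairs. Because the all-trans arrangement is the thermodynamic one, a ring carbon that bears a carbonyl group can be corrected by epimerisation once its neighbours are fixed. The absolute sense cannot be corrected, so one pair of ring carbons has to be set absolutely and the other pair has to follow it.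

There is no chain to assemble. The skeleton is the four-membered ring plus four one-carbon branches, so the ring must come from a [2+2] union or from an existing cyclobutane, and it must then survive every later step without ring opening. The 2-aminoimidazoles are basic, polar and nucleophilic. The pyrrole C–Br bonds do not tolerate hydrogenolysis or long irradiation. A free primary amine on a CH2 arm can cyclise onto a carbonyl group elsewhere on the ring. These groups therefore have to be introduced late.

The feature that opens the structure is the oxidation pattern of the branches. C1, C4 and the two imidazole carbons attached to them form a four-carbon unit at the carboxyl level, held cis on a ring: the carbons of maleic anhydride. C2, C3 and their two CH2N carbons form a four-carbon chain at the aldehyde level. That chain is C2–C5 of D-mannitol once C3=C4 is an E-alkene and C2 and C5 are masked as dioxolane stereocentres.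

## Retrosynthesis

**Amide bonds.** The two amide C–N bonds of 21 are cut last, giving the tetraamine 19 and two molecules of commercial 4-bromo-2-(trichloroacetyl)pyrrole 20. Cutting here keeps the C–Br bonds and the acidic pyrrole N–H out of all the carbonyl chemistry. The forward reaction must acylate the primary alkylamines in the presence of the free 2-aminoimidazoles, which the much lower nucleophilicity of the guanidine-type nitrogens should allow.

**Imidazole rings.** The C4–N3 and C5–N1 bonds of each imidazole in 19 are cut, leading through the Boc-protected 18 to the bis(bromomethyl ketone) 16 and two molecules of N-Boc-guanidine 17. The alternative of attaching preformed imidazoles to the ring needs a C–C coupling at a hindered cyclobutane carbon and a separate amination of imidazole C2. The condensation delivers the amino group and the ring in one operation, from a ketone that sits on an already correct stereocentre. The forward reaction has to run twice on one molecule without the carbamate nitrogens interfering.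

**Bromoacetyl groups.** The CO–CH2Br bond of each arm in 16 is cut, giving the diacid 13 (forward through the mixed anhydride 14 and the diazoketone 15) and behind it the diester 12. The carboxyl carbon thereby becomes imidazole C4, so no redox adjustment is needed at C1 and C4. The forward homologation must tolerate two NHBoc groups, which is standard amino acid practice.

**CH2–N bonds.** The CH2–N bonds of 12 are cut to the dialdehyde 10 and two molecules of tert-butyl carbamate 11. Introducing nitrogen directly as a carbamate is preferred to an amine or an alcohol, because a free amine or hydroxyl on this arm is 1,3-cis to an ester and can lactamise or lactonise. The dialdehyde 10 is the glycol-cleavage product of the bis(dioxolane) 8 (via the tetraol 9), so the aldehyde carbons and their oxidation level come from the chiral pool.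

**C1 configuration.** The diester 8 is the C1 epimer of the cis-diester 7, which is the methanolysis and methylation product (via the half-ester 6) of the anhydride 5. In 7, C1 is the only ring carbon cis to both neighbours, so equilibration has one obvious outcome. This is what allows a cis-fused anhydride to serve as precursor to an all-trans ring.

**Key disconnection.** The C1–C2 and C3–C4 bonds of 5 are cut, giving maleic anhydride 4 and the E-alkene 3. The other [2+2] cut (C1–C4 and C2–C3) would be a head-to-head dimerisation of two identical halves, with head-to-tail and enantioselectivity problems in one step. The crossed cut puts all the stereochemical information into one partner and all the carboxyl carbons into the other. Both partners are trivial compared with 5, which gains one ring, two skeletal bonds and four stereocentres. The forward reaction must add the anhydride to one face of the alkene.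

**Alkene.** The C=C bond of 3 is traced back to the 3,4-diol of 1,2:5,6-di-O-isopropylidene-D-mannitol 1 through the thionocarbonate 2. The threo diol can only give the E-alkene by syn elimination, and the two dioxolane stereocentres are carried over unchanged.

## Roads not taken

**Alternative 1: twofold directed C–H arylation.** The cut is the two ring–imidazole bonds at C1 and C4 on an intact cyclobutane. The (1R,2R)-bis(8-aminoquinoline) amide A2 of trans-cyclobutane-1,2-dicarboxylic acid would be arylated twice with 4-iodo-1-SEM-imidazole A3 under Pd(OAc)2/AgOAc. Each bidentate amide steers the divalent palladium to the methylene C–H cis to it, giving A1.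

- Merits: it is convergent and needs no light. The heteroaryl C–C bonds are made directly, and the absolute configuration comes from a simple resolved diacid.
- Weak points: the imidazole N3 competes with the directing group for palladium, and the second arylation has to occur next to the first on the adjacent methylene. In A1 each imidazole is cis to its amide, so both amide-bearing carbons must be epimerised afterwards. Two robust auxiliaries then have to be removed, two carboxamides reduced to CH2N, and each imidazole aminated at C2 before SEM removal.
- Comparison: this road is better in convergence and in avoiding the ester-to-haloketone sequence. The chosen plan sets against it that all ring bonds and all four branch carbons arrive in one step at the right oxidation level, that the amino group comes with the imidazole ring, and that no directing group has to be cleaved.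

**Alternative 2: transannular enolate coupling.** The cut is the C1–C4 bond alone, with C2–C3 kept as the ring-fusion bond of a diquinane. cis-Bicyclo[3.3.0]octane-3,7-dione A6 would be converted into its twofold-symmetric bis(trimethylsilyl enol ether) A5. Oxidation with (NH4)2Ce(NO3)6 (tetravalent cerium) would then join the two enol carbons to give the tricyclic dione A4.

- Merits: it is the shortest conceivable access to the core. Each two-carbon bridge of A4 spans a 1,3-pair of ring carbons on one face, so cleaving both bridges between C=O and CH2 would give the all-trans pattern with no epimerisation and no facial question.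
- Weak points: oxidative enol ether coupling is established for unstrained five- and six-membered 1,4-diketones, not for closing a cyclobutane inside a cage. The product is a strained 1,4-dione whose new bond is activated for reductive or retro-aldol cleavage. A single enantiomer requires a double enantiotopic enolisation that also selects the chiral bis-enol ether over the meso one. The later C–C cleavages must be regioselective.
- Comparison: if the coupling worked, this road would be stereochemically cleaner and shorter. The chosen plan sets against it a ring-forming reaction of a known type and an absolute configuration taken from the chiral pool.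

**Alternative 3: copper-catalysed [3+1].** The cut is the two ring bonds to one carboxyl-bearing carbon. The enoldiazoacetate A8 would form a copper enolcarbene with Cu(MeCN)4BF4 (monovalent copper) and a chiral bis(oxazoline) ligand. The sulfonium ylide A9 would attack its vinylogous carbon, and the metal-bound carbon would then displace Me2S to close the cyclobutene A7.

- Merits: it is catalytic and enantioselective, runs at low temperature, and gives two differentiated esters. No stoichiometric stereocentres or carbons are discarded, whereas the chosen plan discards two dioxolane stereocentres and loses two carbons as formaldehyde.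
- Weak points: in A7 the ring carbon that must carry a CH2N arm bears a silyloxy group instead of a carbon. A one-carbon homologation at a hindered, enolisable β-keto ester in a strained ring is then required, and two further stereocentres remain to be set. The ring is a donor–acceptor cyclobutene prone to opening. A γ-substituted enoldiazoacetate is a demanding substrate for this cycloaddition.
- Comparison: this road is better in catalytic stereocontrol and atom economy at the key step. The chosen plan sets against it that all four ring substituents are present as carbon at the correct oxidation level after the key step.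

Key step: step 3

**Assumptions.**
- In 18 the Boc group of each imidazole is drawn on the ring nitrogen next to C5, the usual outcome of this condensation; its position is immaterial because step 11 removes it.
- Compound 19 is handled as its tetrakis(trifluoroacetate); its SMILES and that of 21 are those of the free bases.
- Steps 7 to 12 act on both twofold-related arms in one operation, so each consumes two molecules of its reagent; the second molecule is written out on the line of reagents that add atoms.

## Route

Step 1
Reactants: 1 1,2:5,6-di-O-isopropylidene-D-mannitol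
Product: 2 1,2:5,6-di-O-isopropylidene-3,4-O-thiocarbonyl-D-mannitol
Conditions: 1,1'-thiocarbonyldiimidazole, toluene, reflux
Reagents that add atoms: 1,1'-thiocarbonyldiimidazole, S=C(n1ccnc1)n1ccnc1
Why: Double acyl substitution by the vicinal diol on the thiocarbonyl transfer reagent closes the cyclic thionocarbonate (first stage of the Corey–Winter olefination); the acetonides are inert and no stereocentre is touched.

Step 2
Reactants: 2 1,2:5,6-di-O-isopropylidene-3,4-O-thiocarbonyl-D-mannitol
Product: 3 (E)-1,2-bis[(4S)-2,2-dimethyl-1,3-dioxolan-4-yl]ethene
Conditions: P(OMe)3, reflux (about 110 °C)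
Reagents that add atoms: none
Why: Corey–Winter olefination: the phosphite removes sulfur and the resulting 2-ylidene dioxolane loses CO2 in a stereospecific syn cycloreversion, so the threo diol can only give the E-alkene; the dioxolane carbons keep their geometry and are called S only because the substituent priorities change.

Step 3
Reactants: 3 (E)-1,2-bis[(4S)-2,2-dimethyl-1,3-dioxolan-4-yl]ethene; 4 maleic anhydride
Product: 5 (1R,5S,6R,7R)-6,7-bis[(4S)-2,2-dimethyl-1,3-dioxolan-4-yl]-3-oxabicyclo[3.2.0]heptane-2,4-dione
Conditions: hν (medium-pressure Hg lamp, Pyrex filter), Ph2CO (0.2 equiv), degassed MeCN, 5–10 °C, 4 added in portions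
Reagents that add atoms: none
Why: Triplet benzophenone, excited above 300 nm where 3 is transparent, passes its energy to maleic anhydride, whose electrophilic triplet bonds to one alkene carbon to give a triplet 1,4-biradical that closes after spin inversion; the closest known reaction type is the sensitised crossed [2+2] photocycloaddition of maleic anhydride with acyclic E-1,2-disubstituted alkenes such as (E)-1,4-dichlorobut-2-ene. The four-membered ring closes by radical–radical combination within the 1,4-biradical, and because the two anhydride carbons are held in a five-membered ring the fusion at C1 and C4 can only be cis. C2 is set in the first bond-forming event by its (4S)-dioxolane: in the conformer with the allylic C–H in the alkene plane the allylic C–O bond covers one face, and attack anti to it is attack on the si face, which gives R at that carbon. C3 follows from the E geometry, since the biradical should close to the less crowded 2,3-trans ring, and the twofold symmetry of 3 makes the second dioxolane cover the same face, so the two controllers are matched (it is also the face that the empirical anti rule for osmylation of allylic ethers predicts). C1 and C4 add no further isomers, because the two ways of placing the cis-anhydride on a given alkene face are related by the twofold axis. The step therefore needs facial selectivity only, together with preference for the crossed adduct over the anhydride photodimer, which portionwise addition of 4 and filtration of the insoluble dimer should secure. The minor facial isomer has to be removed at 5, 7 or 8, because after step 6 it would become the enantiomer of the product.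

Step 4
Reactants: 5 (1R,5S,6R,7R)-6,7-bis[(4S)-2,2-dimethyl-1,3-dioxolan-4-yl]-3-oxabicyclo[3.2.0]heptane-2,4-dione
Product: 7 dimethyl (1R,2S,3R,4R)-3,4-bis[(4S)-2,2-dimethyl-1,3-dioxolan-4-yl]cyclobutane-1,2-dicarboxylate (1,2-cis diester), via monomethyl half-ester 6 (not isolated)
Conditions: MeOH, DMAP (cat.), PhMe, rt; then TMSCHN2 (hexanes), 0 °C
Reagents that add atoms: methanol, CO; trimethylsilyldiazomethane, C[Si](C)(C)C=[N+]=[N-]
Why: Nucleophilic acyl substitution opens the strained cis-anhydride to the half-ester and O-methylation of the remaining acid with trimethylsilyldiazomethane in methanol completes the diester without the mineral acid that would cleave the acetonides; both regioisomeric half-esters converge on 7 and no stereocentre changes.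

Step 5
Reactants: 7 dimethyl (1R,2S,3R,4R)-3,4-bis[(4S)-2,2-dimethyl-1,3-dioxolan-4-yl]cyclobutane-1,2-dicarboxylate
Product: 8 dimethyl (1S,2S,3R,4R)-3,4-bis[(4S)-2,2-dimethyl-1,3-dioxolan-4-yl]cyclobutane-1,2-dicarboxylate (all-trans diester)
Conditions: NaOMe (0.5 equiv), MeOH, rt
Reagents that add atoms: none
Why: Thermodynamic epimerisation through the ester enolate: C1, the only ring carbon cis to both neighbours, inverts to give the all-trans ring, while C2 and C3 carry no acidifying group and keep the configuration set in step 3.

Step 6
Reactants: 8 dimethyl (1S,2S,3R,4R)-3,4-bis[(4S)-2,2-dimethyl-1,3-dioxolan-4-yl]cyclobutane-1,2-dicarboxylate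
Product: 10 dimethyl (1S,2S,3R,4R)-3,4-diformylcyclobutane-1,2-dicarboxylate, via tetraol diester 9 (not isolated)
Conditions: H5IO6, EtOAc, rt
Reagents that add atoms: none
Why: Periodic acid hydrolyses each terminal acetonide and cleaves the liberated 1,2-diol in the same flask (glycol cleavage through the cyclic periodate ester), so the tetraol has no time to lactonise; the aldehyde carbons are the former C2 and C5 of mannitol and the trans-dialdehyde is the stable arrangement at C2 and C3.

Step 7
Reactants: 10 dimethyl (1S,2S,3R,4R)-3,4-diformylcyclobutane-1,2-dicarboxylate; 11 tert-butyl carbamate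
Product: 12 dimethyl (1S,2S,3R,4R)-3,4-bis{[(tert-butoxycarbonyl)amino]methyl}cyclobutane-1,2-dicarboxylate
Conditions: 11 (2.4 equiv), Et3SiH (6 equiv), TFA (4 equiv), MeCN, 0 °C to rt
Reagents that add atoms: tert-butyl carbamate (second equivalent of 11), CC(C)(C)OC(N)=O
Why: Reductive N-alkylation of a carbamate: acid-catalysed condensation of each of the two aldehydes with one molecule of 11 gives an N-acyliminium ion that takes hydride from the silane, so two molecules of 11 are built in and nitrogen arrives as a non-nucleophilic carbamate that cannot lactamise onto the ring esters; any enolisation at C2 or C3 on the way returns to the favoured trans arrangement.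

Step 8
Reactants: 12 dimethyl (1S,2S,3R,4R)-3,4-bis{[(tert-butoxycarbonyl)amino]methyl}cyclobutane-1,2-dicarboxylate
Product: 13 (1S,2S,3R,4R)-3,4-bis{[(tert-butoxycarbonyl)amino]methyl}cyclobutane-1,2-dicarboxylic acid
Conditions: LiOH·H2O (4 equiv), THF/H2O, 0 °C to rt; then 1 M HCl to pH 3 at 0 °C
Reagents that add atoms: water, O; water (second equivalent), O
Why: Ester saponification of both methyl esters, one hydroxide oxygen entering each carboxyl; the carbamates are stable to hydroxide and the all-trans ring is already at its thermodynamic configuration, so base cannot erode it.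

Step 9
Reactants: 13 (1S,2S,3R,4R)-3,4-bis{[(tert-butoxycarbonyl)amino]methyl}cyclobutane-1,2-dicarboxylic acid
Product: 16 di-tert-butyl {[(1R,2R,3S,4S)-3,4-bis(2-bromoacetyl)cyclobutane-1,2-diyl]bis(methylene)}dicarbamate, via bis(isobutyl carbonic anhydride) 14 (not isolated), via bis(diazomethyl ketone) 15 (not isolated)
Conditions: iBuOCOCl (2.2 equiv), N-methylmorpholine (2.2 equiv), THF, −15 °C; CH2N2 (excess), Et2O, 0 °C; then 48% aq. HBr (2.2 equiv), 0 °C
Reagents that add atoms: diazomethane, C=[N+]=[N-]; diazomethane (second equivalent), C=[N+]=[N-]; hydrogen bromide, Br; hydrogen bromide (second equivalent), Br; isobutyl chloroformate (retained in 14 only), CC(C)COC(Cl)=O; isobutyl chloroformate (second equivalent for 14), CC(C)COC(Cl)=O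
Why: Acylation of diazomethane by each mixed carbonic anhydride (first stage of an Arndt–Eistert sequence) gives the diazomethyl ketone, which HBr protonates at carbon before bromide displaces N2; this is the standard one-pot route to halomethyl ketones of carbamate-protected amino acids, the Boc groups survive brief cold aqueous HBr, and no stereocentre is involved.

Step 10
Reactants: 16 di-tert-butyl {[(1R,2R,3S,4S)-3,4-bis(2-bromoacetyl)cyclobutane-1,2-diyl]bis(methylene)}dicarbamate; 17 N-Boc-guanidine
Product: 18 di-tert-butyl 4,4'-[(1S,2S,3R,4R)-3,4-bis{[(tert-butoxycarbonyl)amino]methyl}cyclobutane-1,2-diyl]bis(2-amino-1H-imidazole-1-carboxylate)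
Conditions: 17 (6 equiv), DMF, rt
Reagents that add atoms: N-Boc-guanidine (second equivalent of 17), CC(C)(C)OC(=O)NC(N)=N
Why: Condensation of an α-bromoketone with an acylguanidine, run on both arms so that one molecule of 17 is built into each ring: N-alkylation at the CH2Br carbon, ring closure of a second guanidine nitrogen onto the ketone and dehydration give the 2-aminoimidazole, with the excess guanidine taking up HBr; the ketone carbon becomes imidazole C4, so C1 and C4 stay as set in step 5.

Step 11
Reactants: 18 di-tert-butyl 4,4'-[(1S,2S,3R,4R)-3,4-bis{[(tert-butoxycarbonyl)amino]methyl}cyclobutane-1,2-diyl]bis(2-amino-1H-imidazole-1-carboxylate)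
Product: 19 4,4'-[(1S,2S,3R,4R)-3,4-bis(aminomethyl)cyclobutane-1,2-diyl]bis(1H-imidazol-2-amine), as its tetrakis(trifluoroacetate)
Conditions: TFA/CH2Cl2 (1:1), 0 °C to rt; evaporation
Reagents that add atoms: none
Why: Acidolysis of all four tert-butoxycarbonyl groups (loss of the tert-butyl cation, then decarboxylation); the protonated amines and aminoimidazolium rings are stable in acid and cannot cyclise.

Step 12
Reactants: 19 4,4'-[(1S,2S,3R,4R)-3,4-bis(aminomethyl)cyclobutane-1,2-diyl]bis(1H-imidazol-2-amine); 20 4-bromo-2-(trichloroacetyl)-1H-pyrrole
Product: 21 sceptrin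
Conditions: 20 (2.1 equiv), iPr2NEt, DMF, rt; reverse-phase chromatography
Reagents that add atoms: 4-bromo-2-(trichloroacetyl)-1H-pyrrole (second equivalent of 20), O=C(c1cc(Br)c[nH]1)C(Cl)(Cl)Cl
Why: Amide formation by haloform-type acyl transfer: each of the two primary alkylamines adds to one molecule of the trichloromethyl ketone and expels chloroform, while the far less nucleophilic guanidine-type nitrogens of the 2-aminoimidazoles should be left alone; no coupling agent is needed, so the C–Br bonds and the pyrrole N–H are untouched.

## Compound list

1 | 1,2:5,6-di-O-isopropylidene-D-mannitol | CC1(C)OC[C@@H](O1)[C@@H](O)[C@H](O)[C@H]1COC(C)(C)O1 | starting material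
2 | 1,2:5,6-di-O-isopropylidene-3,4-O-thiocarbonyl-D-mannitol (trans-4,5-disubstituted 1,3-dioxolane-2-thione) | CC1(C)OC[C@@H](O1)[C@@H](OC2=S)[C@H](O2)[C@H]1COC(C)(C)O1 | intermediate
3 | (E)-1,2-bis[(4S)-2,2-dimethyl-1,3-dioxolan-4-yl]ethene | CC1(C)OC[C@@H](O1)/C=C/[C@H]1COC(C)(C)O1 | intermediate
4 | maleic anhydride | O=C1OC(=O)C=C1 | starting material
5 | (1R,5S,6R,7R)-6,7-bis[(4S)-2,2-dimethyl-1,3-dioxolan-4-yl]-3-oxabicyclo[3.2.0]heptane-2,4-dione (cis-fused anhydride, dioxolanes trans) | O=C3OC(=O)[C@@H]1[C@H]([C@H]4COC(C)(C)O4)[C@@H]([C@H]5COC(C)(C)O5)[C@@H]13 | intermediate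
6 | monomethyl half-ester of the ring-opened anhydride, all ring configurations as in 5 (regioisomer with the ester on C1 drawn; the other converges on 7) | COC(=O)[C@@H]1[C@H]([C@H]2COC(C)(C)O2)[C@@H]([C@H]2COC(C)(C)O2)[C@@H]1C(=O)O | intermediate (not isolated)
7 | dimethyl (1R,2S,3R,4R)-3,4-bis[(4S)-2,2-dimethyl-1,3-dioxolan-4-yl]cyclobutane-1,2-dicarboxylate (esters cis) | COC(=O)[C@@H]1[C@H]([C@H]2COC(C)(C)O2)[C@@H]([C@H]2COC(C)(C)O2)[C@@H]1C(=O)OC | intermediate
8 | dimethyl (1S,2S,3R,4R)-3,4-bis[(4S)-2,2-dimethyl-1,3-dioxolan-4-yl]cyclobutane-1,2-dicarboxylate (all-trans) | COC(=O)[C@H]1[C@H]([C@H]2COC(C)(C)O2)[C@@H]([C@H]2COC(C)(C)O2)[C@@H]1C(=O)OC | intermediate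
9 | dimethyl (1S,2S,3R,4R)-3,4-bis[(1S)-1,2-dihydroxyethyl]cyclobutane-1,2-dicarboxylate | COC(=O)[C@H]1[C@H]([C@H](O)CO)[C@@H]([C@H](O)CO)[C@@H]1C(=O)OC | intermediate (not isolated)
10 | dimethyl (1S,2S,3R,4R)-3,4-diformylcyclobutane-1,2-dicarboxylate (all-trans) | COC(=O)[C@H]1[C@H](C=O)[C@@H](C=O)[C@@H]1C(=O)OC | intermediate
11 | tert-butyl carbamate | CC(C)(C)OC(N)=O | starting material
12 | dimethyl (1S,2S,3R,4R)-3,4-bis{[(tert-butoxycarbonyl)amino]methyl}cyclobutane-1,2-dicarboxylate | COC(=O)[C@H]1[C@H](CNC(=O)OC(C)(C)C)[C@@H](CNC(=O)OC(C)(C)C)[C@@H]1C(=O)OC | intermediate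
13 | (1S,2S,3R,4R)-3,4-bis{[(tert-butoxycarbonyl)amino]methyl}cyclobutane-1,2-dicarboxylic acid | OC(=O)[C@H]1[C@H](CNC(=O)OC(C)(C)C)[C@@H](CNC(=O)OC(C)(C)C)[C@@H]1C(=O)O | intermediate
14 | bis(isobutyl carbonic) mixed anhydride of 13 | CC(C)COC(=O)OC(=O)[C@H]1[C@H](CNC(=O)OC(C)(C)C)[C@@H](CNC(=O)OC(C)(C)C)[C@@H]1C(=O)OC(=O)OCC(C)C | intermediate (not isolated)
15 | bis(diazomethyl ketone), all-trans, both carboxyls of 13 replaced by C(=O)CHN2 | [N-]=[N+]=CC(=O)[C@H]1[C@H](CNC(=O)OC(C)(C)C)[C@@H](CNC(=O)OC(C)(C)C)[C@@H]1C(=O)C=[N+]=[N-] | intermediate (not isolated)
16 | di-tert-butyl {[(1R,2R,3S,4S)-3,4-bis(2-bromoacetyl)cyclobutane-1,2-diyl]bis(methylene)}dicarbamate | BrCC(=O)[C@H]1[C@H](CNC(=O)OC(C)(C)C)[C@@H](CNC(=O)OC(C)(C)C)[C@@H]1C(=O)CBr | intermediate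
17 | N-Boc-guanidine | CC(C)(C)OC(=O)NC(N)=N | starting material
18 | di-tert-butyl 4,4'-[(1S,2S,3R,4R)-3,4-bis{[(tert-butoxycarbonyl)amino]methyl}cyclobutane-1,2-diyl]bis(2-amino-1H-imidazole-1-carboxylate) | CC(C)(C)OC(=O)n1cc(nc1N)[C@H]2[C@H](CNC(=O)OC(C)(C)C)[C@@H](CNC(=O)OC(C)(C)C)[C@@H]2c3cn(C(=O)OC(C)(C)C)c(N)n3 | intermediate
19 | 4,4'-[(1S,2S,3R,4R)-3,4-bis(aminomethyl)cyclobutane-1,2-diyl]bis(1H-imidazol-2-amine), handled as the tetrakis(trifluoroacetate) | Nc1ncc([C@H]2[C@H](CN)[C@@H](CN)[C@@H]2c2cnc(N)[nH]2)[nH]1 | intermediate
20 | 4-bromo-2-(trichloroacetyl)-1H-pyrrole | O=C(c1cc(Br)c[nH]1)C(Cl)(Cl)Cl | starting material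
21 | sceptrin, N,N'-{[(1R,2R,3S,4S)-3,4-bis(2-amino-1H-imidazol-4-yl)cyclobutane-1,2-diyl]bis(methylene)}bis(4-bromo-1H-pyrrole-2-carboxamide) | Nc1ncc([C@H]2[C@H](CNC(=O)c3cc(Br)c[nH]3)[C@@H](CNC(=O)c3cc(Br)c[nH]3)[C@@H]2c2cnc(N)[nH]2)[nH]1 | target

## Step count and least certain steps

Total: 12 steps. Longest linear sequence: 12 steps (1 to 21); compounds 4, 11, 17 and 20 are bought.

**Step 3 (key step).**
- What may go wrong: poor facial discrimination is the main risk. An E-alkene has no allylic strain to lock the reactive conformer, and a stepwise triplet addition is less ordered than osmylation. Reversion of the biradical could also scramble the alkene geometry. Triplet benzophenone could abstract the allylic, oxygen-activated hydrogen or form an oxetane with 3 instead of sensitising 4.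
- First remedies: a weak preference is met by separating the diastereomers at 5, 7 or 8. A reversed preference is met by entering from the mirror-image chiral-pool series.
- Fallback (from 4, rejoining at 12), which gives up substrate control: 4 would be irradiated under the same conditions with commercial (E)-1,4-dichlorobut-2-ene to give the racemic 6,7-trans-bis(chloromethyl) anhydride F1. Methanolysis, esterification and equilibration at the ester carbon would give the racemic all-trans bis(chloromethyl) diester F2. NaN3 in DMF would give the racemic bis(azidomethyl) diester F3. Hydrogenation over Pd/C in the presence of Boc2O would give the racemic bis(carbamate) diester F4. Preparative chromatography of F4 on a chiral stationary phase would deliver 12.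

**Step 7.**
- What may go wrong: a 1,4-dialdehyde meets a carbamate under acid. Enecarbamate formation could epimerise C2 or C3. Once a centre is cis, the first carbamate nitrogen can add to the neighbouring aldehyde and be reduced to a bicyclic pyrrolidine. Partial loss of Boc in TFA, direct reduction of an aldehyde and conversion of only one of the two arms are further losses.
- Fallback (from 10, rejoining at 12): reduction with NaBH4 in MeOH at −20 °C would give the all-trans bis(hydroxymethyl) diester F5. Mitsunobu azidation (PPh3, diisopropyl azodicarboxylate, diphenylphosphoryl azide) would give the bis(azidomethyl) diester F6. Hydrogenation over Pd/C with Boc2O in EtOAc would give 12.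

**Step 9.**
- What may go wrong: the activated carboxyl may be captured intramolecularly by a carbamate nitrogen (bridged N-Boc lactam). Boc may be lost during HBr treatment, and the freed amine would then alkylate itself on the bromoketone. Double conversion may be incomplete.
- Fallback (from 12, rejoining at 18), which avoids carboxyl activation and diazomethane: the diester 12 would be treated with dimethylsulfoxonium methylide (Me3S(O)I, KOtBu, THF) to give the bis(β-keto sulfoxonium ylide) F7. LiCl and MsOH in THF would convert it into the bis(chloromethyl ketone) F8. F8 would be condensed with 17 in DMF (catalytic NaI) to give 18.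

**Step 10.**
- What may go wrong: two annulations must succeed on one molecule. Possible side paths are competing O- or N-alkylation of a carbamate by the bromoketone under the basic conditions, double alkylation of one guanidine by both arms, and incomplete dehydration.
- Fallback (from 16, rejoining at 19), which builds the ring from an aminoketone instead: 16 would be converted with NaN3 into the bis(azidomethyl ketone) F9. Hydrogenation over Pd/C in MeOH with two equivalents of HCl would give the bis(aminomethyl ketone) dihydrochloride F10. Condensation with cyanamide in water at pH 4.5 and 95 °C would give the bis(2-aminoimidazole) bis(carbamate) F11. TFA would then give 19; any loss of Boc during the aqueous heating is harmless.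

## Further compounds

F1 | step 3 | racemic 6,7-trans-6,7-bis(chloromethyl)-3-oxabicyclo[3.2.0]heptane-2,4-dione (cis-fused; one enantiomer drawn) | O=C3OC(=O)[C@@H]1[C@H](CCl)[C@@H](CCl)[C@@H]13
F2 | step 3 | racemic all-trans dimethyl 3,4-bis(chloromethyl)cyclobutane-1,2-dicarboxylate (one enantiomer drawn) | COC(=O)[C@H]1[C@H](CCl)[C@@H](CCl)[C@@H]1C(=O)OC
F3 | step 3 | racemic all-trans dimethyl 3,4-bis(azidomethyl)cyclobutane-1,2-dicarboxylate (one enantiomer drawn) | COC(=O)[C@H]1[C@H](CN=[N+]=[N-])[C@@H](CN=[N+]=[N-])[C@@H]1C(=O)OC
F4 | step 3 | racemic all-trans dimethyl 3,4-bis{[(tert-butoxycarbonyl)amino]methyl}cyclobutane-1,2-dicarboxylate (racemate of 12; one enantiomer drawn) | COC(=O)[C@H]1[C@H](CNC(=O)OC(C)(C)C)[C@@H](CNC(=O)OC(C)(C)C)[C@@H]1C(=O)OC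
F5 | step 7 | dimethyl (1S,2S,3R,4R)-3,4-bis(hydroxymethyl)cyclobutane-1,2-dicarboxylate | COC(=O)[C@H]1[C@H](CO)[C@@H](CO)[C@@H]1C(=O)OC
F6 | step 7 | dimethyl (1S,2S,3R,4R)-3,4-bis(azidomethyl)cyclobutane-1,2-dicarboxylate | COC(=O)[C@H]1[C@H](CN=[N+]=[N-])[C@@H](CN=[N+]=[N-])[C@@H]1C(=O)OC
F7 | step 9 | all-trans bis(β-keto dimethylsulfoxonium ylide), each ester of 12 replaced by C(=O)CH=S(O)Me2 | C[S+](C)(=O)[CH-]C(=O)[C@H]1[C@H](CNC(=O)OC(C)(C)C)[C@@H](CNC(=O)OC(C)(C)C)[C@@H]1C(=O)[CH-][S+](C)(C)=O
F8 | step 9 | di-tert-butyl {[(1R,2R,3S,4S)-3,4-bis(2-chloroacetyl)cyclobutane-1,2-diyl]bis(methylene)}dicarbamate | ClCC(=O)[C@H]1[C@H](CNC(=O)OC(C)(C)C)[C@@H](CNC(=O)OC(C)(C)C)[C@@H]1C(=O)CCl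
F9 | step 10 | di-tert-butyl {[(1R,2R,3S,4S)-3,4-bis(2-azidoacetyl)cyclobutane-1,2-diyl]bis(methylene)}dicarbamate | [N-]=[N+]=NCC(=O)[C@H]1[C@H](CNC(=O)OC(C)(C)C)[C@@H](CNC(=O)OC(C)(C)C)[C@@H]1C(=O)CN=[N+]=[N-]
F10 | step 10 | di-tert-butyl {[(1R,2R,3S,4S)-3,4-bis(2-aminoacetyl)cyclobutane-1,2-diyl]bis(methylene)}dicarbamate, as dihydrochloride | NCC(=O)[C@H]1[C@H](CNC(=O)OC(C)(C)C)[C@@H](CNC(=O)OC(C)(C)C)[C@@H]1C(=O)CN
F11 | step 10 | di-tert-butyl {[(1R,2R,3S,4S)-3,4-bis(2-amino-1H-imidazol-4-yl)cyclobutane-1,2-diyl]bis(methylene)}dicarbamate | Nc1ncc([C@H]2[C@H](CNC(=O)OC(C)(C)C)[C@@H](CNC(=O)OC(C)(C)C)[C@@H]2c2cnc(N)[nH]2)[nH]1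
A1 | alternative 1 | 3,4-bis(1-SEM-imidazol-4-yl)-N,N'-di(quinolin-8-yl)cyclobutane-1,2-dicarboxamide, each imidazole cis to its neighbouring amide, amides trans | C[Si](C)(C)CCOCn1cnc(c1)[C@H]2[C@@H](C(=O)Nc3cccc4cccnc34)[C@H](C(=O)Nc3cccc4cccnc34)[C@@H]2c5cn(COCC[Si](C)(C)C)cn5
A2 | alternative 1 | (1R,2R)-N,N'-di(quinolin-8-yl)cyclobutane-1,2-dicarboxamide | C1[C@@H](C(=O)Nc2cccc3cccnc23)[C@H](C(=O)Nc2cccc3cccnc23)C1
A3 | alternative 1 | 4-iodo-1-{[2-(trimethylsilyl)ethoxy]methyl}imidazole | C[Si](C)(C)CCOCn1cnc(I)c1
A4 | alternative 2 | tricyclo[3.3.0.0(2,6)]octane-3,7-dione, enantiomer as drawn | O=C1[C@H]2[C@H](C3)[C@@H](C1)[C@@H]2C3=O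
A5 | alternative 2 | cis-3,7-bis(trimethylsilyloxy)bicyclo[3.3.0]octa-2,6-diene, twofold-symmetric enantiomer leading to A4 | C[Si](C)(C)OC1=C[C@@H]2CC(O[Si](C)(C)C)=C[C@@H]2C1
A6 | alternative 2 | cis-bicyclo[3.3.0]octane-3,7-dione (meso) | O=C1C[C@@H]2CC(=O)C[C@@H]2C1
A7 | alternative 3 | 4-tert-butyl 1-methyl 3,4-trans-3-(benzyloxymethyl)-2-(tert-butyldimethylsilyloxy)cyclobut-1-ene-1,4-dicarboxylate | COC(=O)C1=C(O[Si](C)(C)C(C)(C)C)[C@H](COCc2ccccc2)[C@H]1C(=O)OC(C)(C)C
A8 | alternative 3 | methyl (Z)-5-(benzyloxy)-3-(tert-butyldimethylsilyloxy)-2-diazopent-3-enoate | COC(=O)C(=[N+]=[N-])/C(O[Si](C)(C)C(C)(C)C)=C/COCc1ccccc1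
A9 | alternative 3 | tert-butyl 2-(dimethylsulfonio)acetate ylide | CC(C)(C)OC(=O)[CH-][S+](C)C
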